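## Retrosynthetic overview

1. Late cuts: the seven benzyl groups come off last. The C3 carboxyl comes from a CH2OTBS group. The side-chain C=C between ring C1 and the (R)-danshensu ester comes from a ring enal, the protected danshensu alcohol and Ph3P=C=C=O as a two-carbon Wittig linchpin.
2. Feature used: in the cyclohexene ring C1–C6, the C1=C2 bond is conjugated to an acceptor on C1. It is followed by four contiguous stereocentres, C3(CO2H)–C4(aryl)–C5(CO2H)–C6(CO2H), with 3,4-trans and 4,6-trans relationships. This is the substitution pattern that an enamine–iminium–enamine [2+2+2] cascade produces.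
3. Key disconnection: C3–C4, C5–C6 and C1=C2 are cut at once. This gives three achiral pieces: 3-silyloxypropanal (C2–C3), the arylidene Meldrum's acid (C4–C5) and a 4-oxobut-2-enoate (C6–C1 plus CHO). One chiral amine sets C3, C4 and C6.
4. The spiro Meldrum ring at C5 is a traceless activator. Opening it with BnOH, with loss of acetone and CO2, leaves the C5 ester and sets C5. The carbocycle is the only ring of the target and is closed in the key step.

Key step: step 4

Convention: ring locants are C1 (alkene carbon bearing the side chain), C2 (=CH), C3, C4, C5, C6. With C1→C6 drawn counter-clockwise, β points to the viewer and α away. The target is 3α-CO2H, 4β-aryl, 5α-CO2H, 6α-CO2H, which is (3R,4S,5R,6R) in these locants, and (R) at the side-chain carbinol carbon.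

Assumption: sodium (R)-3-(3,4-dihydroxyphenyl)lactate (sodium danshensu), 3-(TBSO)propanal, both phosphorus ylides and (R)-diphenylprolinol TMS ether are taken as purchasable.

## Route

Step 1
Reactants: 1 3,4-bis(benzyloxy)benzaldehyde; 2 Meldrum's acid (2,2-dimethyl-1,3-dioxane-4,6-dione)
Product: 3 5-[3,4-bis(benzyloxy)benzylidene]-2,2-dimethyl-1,3-dioxane-4,6-dione
Conditions: piperidine/AcOH (cat.), EtOH, rt, product filtered off
Reagents that add atoms: none
Why: Knoevenagel condensation of an aromatic aldehyde with the strongly C–H acidic cyclic malonate, in which the product crystallises from the medium and no stereocentre is formed.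

Step 2
Reactants: 4 benzyl (triphenylphosphoranylidene)acetate; 5 2,2-dimethoxyacetaldehyde (60 % aq.)
Product: 6 benzyl (E)-4,4-dimethoxybut-2-enoate
Conditions: CH2Cl2/H2O, rt
Reagents that add atoms: none
Why: Wittig olefination with a stabilised ylide, which tolerates the aqueous aldehyde solution and should give the E-enoate.

Step 3
Reactants: 6 benzyl (E)-4,4-dimethoxybut-2-enoate
Product: 7 benzyl (E)-4-oxobut-2-enoate
Conditions: TsOH·H2O (cat.), acetone/H2O, 40 °C
Reagents that add atoms: water, O
Why: Acid-catalysed acetal hydrolysis, to which the benzyl ester and the E-alkene are inert.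

Step 4
Reactants: 8 3-[(tert-butyldimethylsilyl)oxy]propanal; 3 arylidene Meldrum's acid; 7 benzyl (E)-4-oxobut-2-enoate
Product: 11 spiro-Meldrum cyclohexenecarbaldehyde (1-formyl 3α-CH2OTBS 4β-[3,4-bis(benzyloxy)phenyl] 6α-CO2Bn cyclohex-1-ene whose C5 is C5 of a 2,2-dimethyl-1,3-dioxane-4,6-dione), via Michael adduct 9 (not isolated), via dialdehyde 10 (not isolated)
Conditions: (R)-α,α-diphenylprolinol TMS ether (20 mol %), PhCO2H (20 mol %), PhMe, 0 °C, 8 + 3; then 7 in the same flask, 0 °C → rt
Reagents that add atoms: none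
Why: Proposed new method: the amine converts 8 into its E-enamine, which adds to the strongly electrophilic benzylidene carbon of 3 (C3–C4 bond, 9); the acidic 5-substituted Meldrum's acid then adds as its carbanion to the β-carbon of the iminium ion of 7 (C5–C6 bond, 10), and the enamine left behind closes the carbocycle on the C2 aldehyde by a 6-(enolexo)-exo-trig aldol addition, dehydration giving C1=C2 and releasing the catalyst. The closest known reaction type is the enamine–iminium–enamine triple cascade of aldehydes, nitroalkenes and enals, already extended to geminally diactivated arylidene acceptors (α-cyanoacrylates, alkylidene oxindoles) that also build a quaternary C5, but not to arylidene Meldrum's acids paired with a 4-oxoenoate. C3 is controlled by the CPh2(OTMS) group shielding one enamine face, C4 by the synclinal approach of the acceptor to the open face (syn adduct, 3,4-trans in the ring), and C6 by the same group shielding the corresponding face of the E-iminium ion, so that the (R)-catalyst should give 3α,4β,6α; spiro C5 has two identical arms and is not yet stereogenic. The step needs chemoselectivity (enamine to 3, carbanion to 7): 3 is far more electrophilic than free 7 and cannot form an iminium ion, 7 is added only after 3 is consumed, and the iminium ion directs attack to the carbon α to the ester. It also needs the reversible Michael steps to be drained, which the irreversible dehydration secures.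

Step 5
Reactants: 11 spiro-Meldrum cyclohexenecarbaldehyde
Product: 13 dibenzyl 5α,6α-diester enal (1-formyl 3α-CH2OTBS 4β-aryl 5α-CO2Bn 6α-CO2Bn cyclohex-1-ene), via hemimalonate 12 (not isolated)
Conditions: BnOH (10 equiv), DMAP (0.3 equiv), PhMe, 110 °C
Reagents that add atoms: benzyl alcohol, OCc1ccccc1
Why: Nucleophile-catalysed alcoholysis of a 5,5-disubstituted Meldrum's acid (acylal opening with loss of acetone) gives hemimalonate 12, whose thermal decarboxylation gives an ester enol that should be protonated axially on the β face of the half-chair with the C6 ester pseudo-axial (the α face is blocked by that ester, and in the flipped half-chair by the syn-axial C3 side chain), placing the C5 ester equatorial, trans to the aryl group and cis to the C6 ester; acid-free conditions avoid Friedel–Crafts closure of the benzylic Meldrum's acid to an indanone, and ester exchange with BnOH is degenerate.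

Step 6
Reactants: 14 sodium (R)-3-(3,4-dihydroxyphenyl)lactate
Product: 15 benzyl (R)-3-[3,4-bis(benzyloxy)phenyl]-2-hydroxypropanoate
Conditions: BnBr (3.3 equiv), K2CO3, DMF, rt
Reagents that add atoms: benzyl bromide, BrCc1ccccc1
Why: O-alkylation of the carboxylate and of the two phenoxides (Williamson type), in which carbonate does not deprotonate the secondary alcohol, so it stays free and the uninvolved (R)-centre is retained.

Step 7
Reactants: 15 benzyl (R)-3-[3,4-bis(benzyloxy)phenyl]-2-hydroxypropanoate; 16 (triphenylphosphoranylidene)ketene; 13 dibenzyl 5α,6α-diester enal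
Product: 18 fully protected (E)-dienoate (ring as in 13 with C1 bearing (E)-CH=CH-CO2R where R is the (R)-carbinol carbon of 15), via ester ylide 17 (not isolated)
Conditions: 15 + 16, PhMe, 110 °C; then 13, 90 °C
Reagents that add atoms: none
Why: Addition of the alcohol to the cumulated ylide gives the stabilised ester ylide 17, whose Wittig reaction with the enal should give the E-alkene under neutral conditions that leave C3–C6 and the carbinol centre untouched.

Step 8
Reactants: 18 fully protected (E)-dienoate
Product: 19 primary alcohol (3α-CH2OH)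
Conditions: HF·pyridine, THF/pyridine, 0 °C → rt
Reagents that add atoms: none
Why: Fluoride cleavage of a primary TBS ether under buffered, non-basic conditions that spare the benzyl ethers, the benzyl esters and the base-sensitive dienoate.

Step 9
Reactants: 19 primary alcohol
Product: 21 heptabenzyl C3 carboxylic acid (3α-CO2H), via C3 aldehyde 20 (not isolated)
Conditions: TEMPO (0.2 equiv), PhI(OAc)2 (2.5 equiv), MeCN/H2O, rt
Reagents that add atoms: water, O
Why: TEMPO/PhI(OAc)2 oxidation in aqueous acetonitrile takes the alcohol through aldehyde 20 and its hydrate to the acid under weakly acidic conditions, so the doubly activated C3–H should not enolise, and C3 already holds its favoured pseudo-equatorial configuration.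

Step 10
Reactants: 21 heptabenzyl C3 carboxylic acid
Product: 22 target CNP0327643.1
Conditions: BCl3 (excess), pentamethylbenzene, CH2Cl2, −78 → −20 °C; aq. work-up; reversed-phase purification
Reagents that add atoms: none
Why: Lewis-acid debenzylation with a non-basic cation scavenger cleaves aryl benzyl ethers and benzyl esters at low temperature without reducing the diene (as hydrogenolysis would) and without base, so the secondary ester and all five stereocentres should persist.

## Compound list

1 | 3,4-bis(benzyloxy)benzaldehyde | O=Cc1ccc(OCc2ccccc2)c(OCc2ccccc2)c1 | starting material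
2 | Meldrum's acid | CC1(C)OC(=O)CC(=O)O1 | starting material
3 | 5-[3,4-bis(benzyloxy)benzylidene]-2,2-dimethyl-1,3-dioxane-4,6-dione | CC1(C)OC(=O)C(=Cc2ccc(OCc3ccccc3)c(OCc3ccccc3)c2)C(=O)O1 | intermediate
4 | benzyl (triphenylphosphoranylidene)acetate | O=C(C=P(c1ccccc1)(c1ccccc1)c1ccccc1)OCc1ccccc1 | starting material
5 | 2,2-dimethoxyacetaldehyde | COC(OC)C=O | starting material
6 | benzyl (E)-4,4-dimethoxybut-2-enoate | COC(OC)/C=C/C(=O)OCc1ccccc1 | intermediate
7 | benzyl (E)-4-oxobut-2-enoate | O=C/C=C/C(=O)OCc1ccccc1 | intermediate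
8 | 3-[(tert-butyldimethylsilyl)oxy]propanal | O=CCCO[Si](C)(C)C(C)(C)C | starting material
9 | (2R,3S)-3-[3,4-bis(benzyloxy)phenyl]-2-(TBSO-methyl)-3-(2,2-dimethyl-4,6-dioxo-1,3-dioxan-5-yl)propanal | O=C[C@@H](CO[Si](C)(C)C(C)(C)C)[C@H](c1ccc(OCc2ccccc2)c(OCc2ccccc2)c1)C1C(=O)OC(C)(C)OC1=O | intermediate
10 | open-chain dialdehyde (9 alkylated at the Meldrum carbon by CH(CO2Bn)CH2CHO, configured as C6α) | O=C[C@@H](CO[Si](C)(C)C(C)(C)C)[C@H](c1ccc(OCc2ccccc2)c(OCc2ccccc2)c1)C1(C(=O)OC(C)(C)OC1=O)[C@H](CC=O)C(=O)OCc1ccccc1 | intermediate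
11 | spiro-Meldrum cyclohexenecarbaldehyde (3α-CH2OTBS, 4β-aryl, 6α-CO2Bn) | O=CC1=C[C@@H](CO[Si](C)(C)C(C)(C)C)[C@H](c2ccc(OCc3ccccc3)c(OCc3ccccc3)c2)C2(C(=O)OC(C)(C)OC2=O)[C@H]1C(=O)OCc1ccccc1 | intermediate
12 | hemimalonate (5α-CO2Bn, 5β-CO2H) | O=CC1=C[C@@H](CO[Si](C)(C)C(C)(C)C)[C@H](c2ccc(OCc3ccccc3)c(OCc3ccccc3)c2)[C@@](C(=O)O)(C(=O)OCc2ccccc2)[C@H]1C(=O)OCc1ccccc1 | intermediate
13 | dibenzyl 5α,6α-diester enal (3α-CH2OTBS, 4β-aryl) | O=CC1=C[C@@H](CO[Si](C)(C)C(C)(C)C)[C@H](c2ccc(OCc3ccccc3)c(OCc3ccccc3)c2)[C@@H](C(=O)OCc2ccccc2)[C@H]1C(=O)OCc1ccccc1 | intermediate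
14 | sodium (R)-3-(3,4-dihydroxyphenyl)lactate | O[C@H](Cc1ccc(O)c(O)c1)C(=O)[O-].[Na+] | starting material
15 | benzyl (R)-3-[3,4-bis(benzyloxy)phenyl]-2-hydroxypropanoate | O[C@H](Cc1ccc(OCc2ccccc2)c(OCc2ccccc2)c1)C(=O)OCc1ccccc1 | intermediate
16 | (triphenylphosphoranylidene)ketene | O=C=C=P(c1ccccc1)(c1ccccc1)c1ccccc1 | starting material
17 | (triphenylphosphoranylidene)acetate ester of 15 | O=C(C=P(c1ccccc1)(c1ccccc1)c1ccccc1)O[C@H](Cc1ccc(OCc2ccccc2)c(OCc2ccccc2)c1)C(=O)OCc1ccccc1 | intermediate
18 | fully protected (E)-dienoate (3α-CH2OTBS) | O=C(/C=C/C1=C[C@@H](CO[Si](C)(C)C(C)(C)C)[C@H](c2ccc(OCc3ccccc3)c(OCc3ccccc3)c2)[C@@H](C(=O)OCc2ccccc2)[C@H]1C(=O)OCc1ccccc1)O[C@H](Cc1ccc(OCc2ccccc2)c(OCc2ccccc2)c1)C(=O)OCc1ccccc1 | intermediate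
19 | primary alcohol (3α-CH2OH) | O=C(/C=C/C1=C[C@@H](CO)[C@H](c2ccc(OCc3ccccc3)c(OCc3ccccc3)c2)[C@@H](C(=O)OCc2ccccc2)[C@H]1C(=O)OCc1ccccc1)O[C@H](Cc1ccc(OCc2ccccc2)c(OCc2ccccc2)c1)C(=O)OCc1ccccc1 | intermediate
20 | C3 aldehyde (3α-CHO) | O=C(/C=C/C1=C[C@@H](C=O)[C@H](c2ccc(OCc3ccccc3)c(OCc3ccccc3)c2)[C@@H](C(=O)OCc2ccccc2)[C@H]1C(=O)OCc1ccccc1)O[C@H](Cc1ccc(OCc2ccccc2)c(OCc2ccccc2)c1)C(=O)OCc1ccccc1 | intermediate
21 | heptabenzyl C3 carboxylic acid | O=C(/C=C/C1=C[C@@H](C(=O)O)[C@H](c2ccc(OCc3ccccc3)c(OCc3ccccc3)c2)[C@@H](C(=O)OCc2ccccc2)[C@H]1C(=O)OCc1ccccc1)O[C@H](Cc1ccc(OCc2ccccc2)c(OCc2ccccc2)c1)C(=O)OCc1ccccc1 | intermediate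
22 | CNP0327643.1, (1R,2R,3S,4R)-3-(3,4-dihydroxyphenyl)-6-[(E)-3-{[(1R)-1-carboxy-2-(3,4-dihydroxyphenyl)ethyl]oxy}-3-oxoprop-1-enyl]cyclohex-5-ene-1,2,4-tricarboxylic acid | O=C(/C=C/C1=C[C@@H](C(=O)O)[C@H](c2ccc(O)c(O)c2)[C@@H](C(=O)O)[C@H]1C(=O)O)O[C@H](Cc1ccc(O)c(O)c1)C(=O)O | target

## Step count and risks

Total step count: 10. Longest linear sequence: 8 (steps 2, 3, 4, 5, 7, 8, 9, 10).

**Step 4 (bears the label).**
- What may go wrong: the secondary amine may be tied up by reversible aza-Michael addition to, or retro-Knoevenagel cleavage of, the arylidene Meldrum's acid. The second Michael addition may also revert, because the Meldrum carbanion is an excellent leaving group. Either way turnover or facial selectivity would be lost.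
- Fallback (known chemistry), setting out from 1 and coming back at 12: Knoevenagel condensation of 1 with benzyl cyanoacetate gives benzyl (E)-2-cyano-3-[3,4-bis(benzyloxy)phenyl]acrylate F1. This belongs to the α-cyanoacrylate class for which the aldehyde/acceptor/enal triple cascade is established. With 8, 7, the same (R)-catalyst and an aromatic acid co-catalyst it should give the 5-cyano-5-(benzyloxycarbonyl)cyclohexenecarbaldehyde F2; either C5 epimer serves. Neutral hydration of the nitrile with a Pt(II) phosphinito catalyst in aqueous EtOH gives the primary amide F3. Nitrosative hydrolysis (t-BuONO, AcOH) then gives hemimalonate 12, which is decarboxylated as in step 5.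

**Step 5.**
- What may go wrong: poor facial selectivity in the protonation of the ester enol if the flipped half-chair (aryl axial) competes. The resulting C5 epimer mixture could not be corrected with base without risking migration of the C1=C2 bond.
- Fallback, setting out from 11 and coming back at 19: the C5 hydrogen is installed at a bridgehead instead. HF·pyridine frees the 3α-CH2OH group of 11. This group can reach only the α carbonyl of the spiro acylal and opens it, with loss of acetone, to the bridged δ-lactone acid F4 (a 3-oxabicyclo[3.3.1]nonenone), so the retained C5 carbonyl is the α one. Thermal decarboxylation of this acid is blocked because the enol would be a bridgehead alkene, so the β-CO2H is removed by Barton decarboxylation. 1-Hydroxypyridine-2(1H)-thione and DCC give the thiohydroxamate ester F5. Irradiation with t-BuSH then gives the bridged lactone F6, since the bridgehead radical can accept hydrogen only on the β face. Distannoxane-catalysed alcoholysis with BnOH opens the strained lactone to the hydroxy enal diester F7. Wittig reaction with ylide 17, made as in step 7, gives 19 directly.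

**Step 7.**
- What may go wrong: slow addition of the hindered α-hydroxy ester to the cumulated ylide and sluggish olefination of the doubly flanked enal, so that long heating loses material through double-bond migration.
- Fallback, setting out from 13 and coming back at 18: the C=C bond is made first with a small ylide, and the fragments are then joined at the C–O bond. Wittig reaction of 13 with tert-butyl (triphenylphosphoranylidene)acetate gives the tert-butyl dienoate F8. TMSOTf/2,6-lutidine cleaves the tert-butyl ester without touching the TBS ether and gives the dienoic acid F9. Steglich esterification (DCC, DMAP) with alcohol 15 gives 18.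

## Further compounds

F1 | step 4 | benzyl (E)-2-cyano-3-[3,4-bis(benzyloxy)phenyl]acrylate | N#C/C(=C\c1ccc(OCc2ccccc2)c(OCc2ccccc2)c1)C(=O)OCc1ccccc1
F2 | step 4 | 5-cyano-5-(benzyloxycarbonyl)cyclohexenecarbaldehyde (3α-CH2OTBS, 4β-aryl, 6α-CO2Bn) | O=CC1=C[C@@H](CO[Si](C)(C)C(C)(C)C)[C@H](c2ccc(OCc3ccccc3)c(OCc3ccccc3)c2)[C@@](C#N)(C(=O)OCc2ccccc2)[C@H]1C(=O)OCc1ccccc1
F3 | step 4 | 5-carbamoyl-5-(benzyloxycarbonyl)cyclohexenecarbaldehyde | O=CC1=C[C@@H](CO[Si](C)(C)C(C)(C)C)[C@H](c2ccc(OCc3ccccc3)c(OCc3ccccc3)c2)[C@@](C(N)=O)(C(=O)OCc2ccccc2)[C@H]1C(=O)OCc1ccccc1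
F4 | step 5 | bridged δ-lactone acid (C3-CH2-O-CO-C5 bridge on the α face, 5β-CO2H) | O=CC1=C[C@@H](CO2)[C@H](c3ccc(OCc4ccccc4)c(OCc4ccccc4)c3)[C@@](C(=O)O)(C2=O)[C@H]1C(=O)OCc1ccccc1
F5 | step 5 | thiohydroxamate ester of F4 | O=CC1=C[C@@H](CO2)[C@H](c3ccc(OCc4ccccc4)c(OCc4ccccc4)c3)[C@@](C(=O)ON3C=CC=CC3=S)(C2=O)[C@H]1C(=O)OCc1ccccc1
F6 | step 5 | bridged lactone (5β-H) | O=CC1=C[C@@H](CO2)[C@H](c3ccc(OCc4ccccc4)c(OCc4ccccc4)c3)[C@@H](C2=O)[C@H]1C(=O)OCc1ccccc1
F7 | step 5 | hydroxy enal diester (3α-CH2OH, 5α,6α-CO2Bn) | O=CC1=C[C@@H](CO)[C@H](c2ccc(OCc3ccccc3)c(OCc3ccccc3)c2)[C@@H](C(=O)OCc2ccccc2)[C@H]1C(=O)OCc1ccccc1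
F8 | step 7 | tert-butyl dienoate | CC(C)(C)OC(=O)/C=C/C1=C[C@@H](CO[Si](C)(C)C(C)(C)C)[C@H](c2ccc(OCc3ccccc3)c(OCc3ccccc3)c2)[C@@H](C(=O)OCc2ccccc2)[C@H]1C(=O)OCc1ccccc1
F9 | step 7 | dienoic acid | OC(=O)/C=C/C1=C[C@@H](CO[Si](C)(C)C(C)(C)C)[C@H](c2ccc(OCc3ccccc3)c(OCc3ccccc3)c2)[C@@H](C(=O)OCc2ccccc2)[C@H]1C(=O)OCc1ccccc1
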